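## Retrosynthetic overview

1. Target 12 ⇒ p-quinone methide 10 by the C7–O bond. The oxolane is the only ring and is closed last, by attack of the 9'-OH on C7, as in the biosynthesis of 7,9'-epoxylignans. Here 10 comes from dehydrogenation of the C7–H2 of the open-chain keto diol 9.
2. 9 ⇒ γ-hydroxy ketone 6 + formaldehyde (C8'–C9' aldol).
3. 6 ⇒ aldehyde 2 + phenacyl bromide 4 (C8–C8' bond). A catalyst-controlled radical α-alkylation sets C8, the one centre that cannot equilibrate; C7 and C8' are set from it in the last step.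
4. 2 ⇐ coniferaldehyde 1; 4 ⇐ acetosyringone 3.

Numbering: lignan numbering is used, guaiacyl unit C7–C8–C9 and syringyl unit C7'–C8'–C9'. The target is (7S,8R,8'S), all-trans on the oxolane.

Assumption: the (2R,5S)-imidazolidinone is taken to give the (R)-aldehyde (Si-face attack on the E-enamine, as recalled for the parent alkylation); if the sense proved opposite, the (2S,5R) catalyst would be used.

## Route

Step 1
Reactants: 1 coniferaldehyde, (E)-3-(4-hydroxy-3-methoxyphenyl)prop-2-enal
Product: 2 3-(4-hydroxy-3-methoxyphenyl)propanal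
Conditions: H2 (1 atm), 5% Pd/C, EtOAc, rt, stopped after 1 equiv H2
Reagents that add atoms: none
Why: Catalytic hydrogenation over palladium on carbon saturates the conjugated C=C much faster than the aldehyde or the arene; no stereocentre is formed.

Step 2
Reactants: 3 acetosyringone, 1-(4-hydroxy-3,5-dimethoxyphenyl)ethan-1-one
Product: 4 2-bromo-1-(4-hydroxy-3,5-dimethoxyphenyl)ethan-1-one
Conditions: CuBr2 (2.0 equiv), EtOAc/CHCl3 1:1, reflux
Reagents that add atoms: copper dibromide (CuBr2), Br[Cu]Br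
Why: King-type α-bromination of an aryl methyl ketone with CuBr2 goes through the enol and tolerates the free phenol, whose ortho positions are both blocked by OMe; no stereocentre is formed.

Step 3
Reactants: 2 3-(4-hydroxy-3-methoxyphenyl)propanal (2 equiv); 4 2-bromo-1-(4-hydroxy-3,5-dimethoxyphenyl)ethan-1-one (1 equiv)
Product: 6 (3R)-4-hydroxy-3-[(4-hydroxy-3-methoxyphenyl)methyl]-1-(4-hydroxy-3,5-dimethoxyphenyl)butan-1-one, via keto aldehyde 5 (not isolated)
Conditions: Ru(bpy)3Cl2 (0.5 mol%), (2R,5S)-2-tert-butyl-3,5-dimethylimidazolidin-4-one·TfOH (20 mol%), 2,6-lutidine (2 equiv), degassed DMF, fluorescent light, rt; then NaBH4, MeOH, 0 °C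
Reagents that add atoms: none
Why: Photoredox organocatalytic α-alkylation of an aldehyde (MacMillan type): the phenacyl radical released from 4 by the reduced photocatalyst adds to the open Si face of the E-enamine of 2 and sets C8 as R, and the in-situ NaBH4 reduction takes only the aldehyde (the p-hydroxyaryl ketone is deactivated as its phenolate), which makes the new centre non-enolisable.

Step 4
Reactants: 6 (3R)-4-hydroxy-3-[(4-hydroxy-3-methoxyphenyl)methyl]-1-(4-hydroxy-3,5-dimethoxyphenyl)butan-1-one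
Product: 9 (2RS,3R)-4-hydroxy-3-[(4-hydroxy-3-methoxyphenyl)methyl]-2-(hydroxymethyl)-1-(4-hydroxy-3,5-dimethoxyphenyl)butan-1-one, via tetrakis-TMS silyl enol ether 7 (not isolated), via tris-TMS aldol adduct 8 (not isolated)
Conditions: TMSOTf (4.5 equiv), Et3N (6 equiv), CH2Cl2, 0 °C; then 37% aq. HCHO, Yb(OTf)3 (10 mol%), THF, rt; then 1 M HCl, MeOH, 0 °C
Reagents that add atoms: formaldehyde, C=O (trimethylsilyl triflate, C[Si](C)(C)OS(=O)(=O)C(F)(F)F, puts silicon only into 7 and 8, none remains in 9)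
Why: Mukaiyama aldol hydroxymethylation in aqueous medium (lanthanide triflate catalysis): persilylation masks the three OH groups and gives the only possible enol ether (C7'=C8'), which adds to formaldehyde before the O–TMS groups hydrolyse; the new C8' centre forms unselectively and is corrected in step 5.

Step 5
Reactants: 9 (2RS,3R)-4-hydroxy-3-[(4-hydroxy-3-methoxyphenyl)methyl]-2-(hydroxymethyl)-1-(4-hydroxy-3,5-dimethoxyphenyl)butan-1-one
Product: 12 [(3S,4R,5S)-5-(4-hydroxy-3-methoxyphenyl)-4-(hydroxymethyl)oxolan-3-yl](4-hydroxy-3,5-dimethoxyphenyl)methanone, via p-quinone methide 10 (not isolated), via 8'-epimer 11 (not isolated)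
Conditions: DDQ (1.0 equiv), 1,4-dioxane, 10 °C to rt; aq. NaHCO3 wash; then K2CO3, MeOH, rt
Reagents that add atoms: none
Why: Quinone dehydrogenation of the p-alkylguaiacol gives the quinone methide of the biosynthesis, the 9'-OH closes the oxolane by 5-exo oxa-1,6-addition anti to the C8 substituents (sets C7 as S, 7,8-trans; an oxetane from the 9-OH is not viable), and base epimerisation through the enolate drives C8' to the all-trans isomer (8'S).

## Compound list

1 | coniferaldehyde, (E)-3-(4-hydroxy-3-methoxyphenyl)prop-2-enal | COc1cc(/C=C/C=O)ccc1O | starting material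
2 | 3-(4-hydroxy-3-methoxyphenyl)propanal | COc1cc(CCC=O)ccc1O | intermediate
3 | acetosyringone, 1-(4-hydroxy-3,5-dimethoxyphenyl)ethan-1-one | COc1cc(C(C)=O)cc(OC)c1O | starting material
4 | 2-bromo-1-(4-hydroxy-3,5-dimethoxyphenyl)ethan-1-one | COc1cc(C(=O)CBr)cc(OC)c1O | intermediate
5 | (2R)-2-[(4-hydroxy-3-methoxyphenyl)methyl]-4-(4-hydroxy-3,5-dimethoxyphenyl)-4-oxobutanal | COc1cc(C[C@@H](C=O)CC(=O)c2cc(OC)c(O)c(OC)c2)ccc1O | intermediate (not isolated)
6 | (3R)-4-hydroxy-3-[(4-hydroxy-3-methoxyphenyl)methyl]-1-(4-hydroxy-3,5-dimethoxyphenyl)butan-1-one | COc1cc(C[C@@H](CO)CC(=O)c2cc(OC)c(O)c(OC)c2)ccc1O | intermediate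
7 | tetrakis-O-TMS derivative of 6: (Z)-silyl enol ether at C7'=C8', TMS ethers on both phenols and the 9-OH, C8 R | COc1cc(C[C@@H](CO[Si](C)(C)C)/C=C(\O[Si](C)(C)C)c2cc(OC)c(O[Si](C)(C)C)c(OC)c2)ccc1O[Si](C)(C)C | intermediate (not isolated)
8 | tris-O-TMS aldol adduct: 9 with TMS on both phenols and the 9-OH, 9'-OH free, C8 R, both C8' epimers | COc1cc(C[C@@H](CO[Si](C)(C)C)C(CO)C(=O)c2cc(OC)c(O[Si](C)(C)C)c(OC)c2)ccc1O[Si](C)(C)C | intermediate (not isolated)
9 | (2RS,3R)-4-hydroxy-3-[(4-hydroxy-3-methoxyphenyl)methyl]-2-(hydroxymethyl)-1-(4-hydroxy-3,5-dimethoxyphenyl)butan-1-one | COc1cc(C[C@@H](CO)C(CO)C(=O)c2cc(OC)c(O)c(OC)c2)ccc1O | intermediate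
10 | p-quinone methide of 9: guaiacyl ring as 2-methoxycyclohexa-2,5-dien-1-one with exocyclic C1=C7, C8 unchanged, both C8' epimers | COC1=CC(=C[C@@H](CO)C(CO)C(=O)c2cc(OC)c(O)c(OC)c2)C=CC1=O | intermediate (not isolated)
11 | [(3R,4R,5S)-5-(4-hydroxy-3-methoxyphenyl)-4-(hydroxymethyl)oxolan-3-yl](4-hydroxy-3,5-dimethoxyphenyl)methanone, the 8'-epimer of the target | COc1cc([C@H]2OC[C@H](C(=O)c3cc(OC)c(O)c(OC)c3)[C@@H]2CO)ccc1O | intermediate (not isolated)
12 | [(3S,4R,5S)-5-(4-hydroxy-3-methoxyphenyl)-4-(hydroxymethyl)oxolan-3-yl](4-hydroxy-3,5-dimethoxyphenyl)methanone | COc1cc([C@H]2OC[C@@H](C(=O)c3cc(OC)c(O)c(OC)c3)[C@@H]2CO)ccc1O | target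

## Step count and risks

Total step count: 5. Longest linear sequence: 4 steps (1 → 2 → 6 → 9 → 12).

**Most likely to fail, first: step 3.** The radical alkylation is run with two free phenols. Phenolic O–H donors can quench the phenacyl radical, and the electron-rich bromide is reduced more slowly than the parent phenacyl bromide. The points in its favour are that 2,6-lutidine does not make phenolates (so no O-phenacylation), DMF hydrogen-bonds the phenols and slows H-atom transfer, and the excited photocatalyst does not oxidise neutral phenols. The fallback masks both phenols so that the radical chain sees no O–H donor. It sets out from 2 and 4. Acetylation (Ac2O, pyridine for 2; Ac2O, cat. H2SO4 for 4) gives 2-methoxy-4-(3-oxopropyl)phenyl acetate F1 and 4-(2-bromoacetyl)-2,6-dimethoxyphenyl acetate F2. The same photoredox alkylation then gives 4-[(2R)-4-(4-acetoxy-3,5-dimethoxyphenyl)-2-formyl-4-oxobutyl]-2-methoxyphenyl acetate F3, which is not isolated. NaBH4 at −40 °C reduces it to 4-[(2R)-4-(4-acetoxy-3,5-dimethoxyphenyl)-2-(hydroxymethyl)-4-oxobutyl]-2-methoxyphenyl acetate F4. Methanolysis (K2CO3, MeOH, 0 °C) returns to the route at 6.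

**Second: step 4.** The silyl enol ether may hydrolyse faster than it adds, a second hydroxymethylation or dehydration to the enone may occur, and 6 may partly react through its cyclic hemiketal or the derived 2,3-dihydrofuran (which would give the same product by a Prins-type addition). The fallback replaces the Lewis-acid aldol by a base aldol on phenol-protected material. It sets out from 6. Phenol-selective benzylation (BnBr, K2CO3, acetone) gives (3R)-3-[(4-benzyloxy-3-methoxyphenyl)methyl]-1-(4-benzyloxy-3,5-dimethoxyphenyl)-4-hydroxybutan-1-one F5. Hydroxymethylation (paraformaldehyde, K2CO3, DMSO, rt) gives (2RS,3R)-3-[(4-benzyloxy-3-methoxyphenyl)methyl]-1-(4-benzyloxy-3,5-dimethoxyphenyl)-4-hydroxy-2-(hydroxymethyl)butan-1-one F6. Hydrogenolysis (H2, Pd/C, EtOAc) returns to the route at 9.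

**Third: step 5.** The product is itself a p-hydroxybenzyl ether and can be oxidised further by DDQ. The quinone methide can tautomerise to the styrene, which would erase C8. It can also be trapped by the enol or hemiketal oxygen, or close to the 7,8-cis isomer. The fallback separates oxidation from ring closure. It sets out from 9. DDQ (1.0 equiv) in MeOH/CH2Cl2 traps the quinone methide with solvent to give (3R)-4-hydroxy-3-[(4-hydroxy-3-methoxyphenyl)(methoxy)methyl]-2-(hydroxymethyl)-1-(4-hydroxy-3,5-dimethoxyphenyl)butan-1-one F7, a mixture at C7 and C8' that is stable and freed from oxidant. Camphorsulfonic acid (10 mol%) in CH2Cl2 at rt then re-ionises the benzylic ether, and the 9'-OH closes the ring with loss of methanol under thermodynamic control; the 7'-keto group deactivates the syringyl ring against aryltetralin formation. The same K2CO3/MeOH equilibration returns to the route at 12.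

## Further compounds

F1 | step 3 | 2-methoxy-4-(3-oxopropyl)phenyl acetate | COc1cc(CCC=O)ccc1OC(C)=O
F2 | step 3 | 4-(2-bromoacetyl)-2,6-dimethoxyphenyl acetate | COc1cc(C(=O)CBr)cc(OC)c1OC(C)=O
F3 | step 3 | 4-[(2R)-4-(4-acetoxy-3,5-dimethoxyphenyl)-2-formyl-4-oxobutyl]-2-methoxyphenyl acetate | COc1cc(C[C@@H](C=O)CC(=O)c2cc(OC)c(OC(C)=O)c(OC)c2)ccc1OC(C)=O
F4 | step 3 | 4-[(2R)-4-(4-acetoxy-3,5-dimethoxyphenyl)-2-(hydroxymethyl)-4-oxobutyl]-2-methoxyphenyl acetate | COc1cc(C[C@@H](CO)CC(=O)c2cc(OC)c(OC(C)=O)c(OC)c2)ccc1OC(C)=O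
F5 | step 4 | (3R)-3-[(4-benzyloxy-3-methoxyphenyl)methyl]-1-(4-benzyloxy-3,5-dimethoxyphenyl)-4-hydroxybutan-1-one | COc1cc(C[C@@H](CO)CC(=O)c2cc(OC)c(OCc3ccccc3)c(OC)c2)ccc1OCc1ccccc1
F6 | step 4 | (2RS,3R)-3-[(4-benzyloxy-3-methoxyphenyl)methyl]-1-(4-benzyloxy-3,5-dimethoxyphenyl)-4-hydroxy-2-(hydroxymethyl)butan-1-one | COc1cc(C[C@@H](CO)C(CO)C(=O)c2cc(OC)c(OCc3ccccc3)c(OC)c2)ccc1OCc1ccccc1
F7 | step 5 | (3R)-4-hydroxy-3-[(4-hydroxy-3-methoxyphenyl)(methoxy)methyl]-2-(hydroxymethyl)-1-(4-hydroxy-3,5-dimethoxyphenyl)butan-1-one | COc1cc(C(OC)[C@@H](CO)C(CO)C(=O)c2cc(OC)c(O)c(OC)c2)ccc1O
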